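The oxane ring (O1, C2 to C6; C2 carries the decalin) is made last, by forming its O1–C6 and C5–Cl bonds together: the anti, vicinal oxygen/chlorine pair on C6(CH3)2–C5H is the retron of chlorenium addition to a prenyl alkene captured by a tertiary alcohol. The precursor is the cis-octalone 13 carrying a (2R)-2-hydroxy-6-methylhept-5-en-2-yl chain. One 6-endo chloroetherification closes the ring, makes both bonds and sets C5, relayed from the carbinol centre C2 through a chair transition state. The decalin is built beforehand by an intramolecular Diels–Alder reaction of a nerol-derived trienone; the formamide-bearing centre follows.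

Key step: step 8

Assumption: 9 is drawn as the open hydroxy aldehyde although it should exist mainly as its six-membered lactol, and 11 is carried on as a mixture of epimers at the allylic carbinol carbon, which is oxidised in step 7.

Step 1
Reactants: 1 nerol [(2Z)-3,7-dimethylocta-2,6-dien-1-ol]
Product: 2 [(2S,3R)-3-methyl-3-(4-methylpent-3-en-1-yl)oxiran-2-yl]methanol
Conditions: Ti(OiPr)4 (5 mol %), L-(+)-diethyl tartrate (6 mol %), t-BuOOH, 4 Å molecular sieves, CH2Cl2, −20 °C
Reagents that add atoms: tert-butyl hydroperoxide, CC(C)(C)OO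
Why: Sharpless asymmetric epoxidation acts only on the allylic-alcohol alkene and, with the L-(+)-tartrate, should deliver oxygen to the face that gives the (2S,3R)-epoxide, so that C-3 already has the configuration of the later oxane carbon C2.

Step 2
Reactants: 2 [(2S,3R)-3-methyl-3-(4-methylpent-3-en-1-yl)oxiran-2-yl]methanol; 3 [2-(1,3-dioxolan-2-yl)ethyl]magnesium bromide
Product: 4 (2R,3R)-2-[2-(1,3-dioxolan-2-yl)ethyl]-3,7-dimethyloct-6-ene-1,3-diol
Conditions: 3 (3 equiv), CuI (10 mol %), THF, −30 → 0 °C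
Reagents that add atoms: [2-(1,3-dioxolan-2-yl)ethyl]magnesium bromide (compound 3), Br[Mg]CCC1OCCO1
Why: Copper-catalysed Grignard opening of a 2,3-epoxy alcohol, in which the fully substituted C-3 leaves only C-2 open to SN2 attack, so that inversion at C-2 sets the future decalin carbon C-4 as (R) next to the untouched (R)-carbinol.

Step 3
Reactants: 4 (2R,3R)-2-[2-(1,3-dioxolan-2-yl)ethyl]-3,7-dimethyloct-6-ene-1,3-diol; 5 1-(triphenyl-λ5-phosphanylidene)propan-2-one
Product: 7 (3E,5R,6R)-5-[2-(1,3-dioxolan-2-yl)ethyl]-6-hydroxy-6,10-dimethylundeca-3,9-dien-2-one, via hydroxy aldehyde 6 (not isolated)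
Conditions: TEMPO (10 mol %), PhI(OAc)2, CH2Cl2, rt; then 5, 40 °C
Reagents that add atoms: 1-(triphenyl-λ5-phosphanylidene)propan-2-one (compound 5), CC(=O)C=P(c1ccccc1)(c1ccccc1)c1ccccc1
Why: The TEMPO/PhI(OAc)2 oxidation touches only the primary alcohol, and the stabilised Wittig ylide traps the base-sensitive β-hydroxy aldehyde in the same flask under neutral conditions, which should give the (E)-enone without epimerisation or retro-aldol cleavage.

Step 4
Reactants: 7 (3E,5R,6R)-5-[2-(1,3-dioxolan-2-yl)ethyl]-6-hydroxy-6,10-dimethylundeca-3,9-dien-2-one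
Product: 8 (3E,5R,6R)-5-[2-(1,3-dioxolan-2-yl)ethyl]-2,6,10-trimethylundeca-1,3,9-trien-6-ol
Conditions: Cp2Ti(μ-Cl)(μ-CH2)AlMe2 (2.5 equiv), pyridine (cat.), THF/toluene, −40 → 0 °C
Reagents that add atoms: Tebbe reagent Cp2Ti(μ-Cl)(μ-CH2)AlMe2, C[Al-]1(C)C[Ti](C2C=CC=C2)(C2C=CC=C2)[Cl+]1
Why: Tebbe methylenation is a non-basic carbonyl olefination, so the methyl ketone should become the 2-methyl-1,3-diene without deprotonation at the γ-stereocentre and without fragmentation of the only transiently metalated tertiary alcohol.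

Step 5
Reactants: 8 (3E,5R,6R)-5-[2-(1,3-dioxolan-2-yl)ethyl]-2,6,10-trimethylundeca-1,3,9-trien-6-ol
Product: 9 (4R,5R)-5-hydroxy-5,9-dimethyl-4-[(1E)-3-methylbuta-1,3-dien-1-yl]dec-8-enal
Conditions: AcOH/THF/H2O (3:1:1), 40 °C
Reagents that add atoms: water, O
Why: Mild acid hydrolysis of the dioxolane is assisted by the δ-hydroxyl, which takes up the aldehyde as a lactol, while the diene, the isolated alkene and the non-allylic tertiary alcohol should tolerate dilute acetic acid.

Step 6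
Reactants: 9 (4R,5R)-5-hydroxy-5,9-dimethyl-4-[(1E)-3-methylbuta-1,3-dien-1-yl]dec-8-enal; 10 vinylmagnesium bromide
Product: 11 (6R,7R)-7,11-dimethyl-6-[(1E)-3-methylbuta-1,3-dien-1-yl]dodeca-1,10-diene-3,7-diol
Conditions: CH2=CHMgBr (3.5 equiv), THF, −78 → 0 °C
Reagents that add atoms: vinylmagnesium bromide (compound 10), C=C[Mg]Br
Why: Grignard 1,2-addition to the aldehyde released from the lactol equilibrium; the new carbinol centre is formed without control and is removed in the next step.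

Step 7
Reactants: 11 (6R,7R)-7,11-dimethyl-6-[(1E)-3-methylbuta-1,3-dien-1-yl]dodeca-1,10-diene-3,7-diol
Product: 13 (4R,4aS,8aS)-4-[(2R)-2-hydroxy-6-methylhept-5-en-2-yl]-6-methyl-3,4,4a,7,8,8a-hexahydronaphthalen-1(2H)-one, via trienone 12 (not isolated)
Conditions: Dess–Martin periodinane, NaHCO3, CH2Cl2, 0 °C → rt; then toluene, BHT (cat.), 50 °C
Reagents that add atoms: none
Why: Dess–Martin oxidation of the secondary allylic alcohol gives a 1,7,9-decatrien-3-one that should undergo intramolecular Diels–Alder reaction through the endo transition state (carbonyl under the diene) to the cis-fused octalone, the allylic stereocentre holding its hydrogen in the diene plane (least allylic 1,3-strain) and its bulky carbinol substituent away from the dienophile, which sets C-4a and C-8a relative to C-4.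

Step 8
Reactants: 13 (4R,4aS,8aS)-4-[(2R)-2-hydroxy-6-methylhept-5-en-2-yl]-6-methyl-3,4,4a,7,8,8a-hexahydronaphthalen-1(2H)-one
Product: 14 (4R,4aS,8aS)-4-[(2R,5S)-5-chloro-2,6,6-trimethyloxan-2-yl]-6-methyl-3,4,4a,7,8,8a-hexahydronaphthalen-1(2H)-one
Conditions: N-chlorosuccinimide (1.1 equiv), Ph3P=S (10 mol %), CH2Cl2, −40 → −10 °C, dark
Reagents that add atoms: N-chlorosuccinimide, O=C1CCC(=O)N1Cl
Why: Haloetherification: Ph3P=S activates N-chlorosuccinimide as a chlorosulfonium donor that transfers Cl+ to the 2-methylbut-2-enyl terminus while the tertiary hydroxyl attacks in concert (nucleophile-assisted alkene activation), which is why the side-chain alkene should react faster than the more hindered ring alkene that has no internal nucleophile. The closest known reaction type is the bromo- or chloroetherification of bishomoallylic tertiary alcohols that gives the 3-halo-2,2-dimethyloxanes of marine terpenoids. The oxane closes in the 6-endo mode, the oxygen opening the unsymmetrical chloriranium ion at its tertiary carbon (Markovnikov sense), in competition with 5-exo closure to an oxolane carrying a 2-chloropropan-2-yl group. The new stereocentre C5 is controlled by the existing carbinol centre C2: in the chair transition state the bulky octalonyl group is equatorial and the methyl axial, and anti addition then places chlorine equatorial, trans to the octalonyl group, that is (5S). The step needs chemoselectivity (side-chain over ring alkene), regioselectivity (6-endo over 5-exo) and facial selectivity, which the pendant hydroxyl, the gem-dimethyl terminus and the quaternary carbinol centre are expected to secure in that order.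

Step 9
Reactants: 14 (4R,4aS,8aS)-4-[(2R,5S)-5-chloro-2,6,6-trimethyloxan-2-yl]-6-methyl-3,4,4a,7,8,8a-hexahydronaphthalen-1(2H)-one; 15 (R)-2-methylpropane-2-sulfinamide
Product: 16 (R)-N-[(1E,4R,4aR,8aS)-4-[(2R,5S)-5-chloro-2,6,6-trimethyloxan-2-yl]-6-methyl-3,4,4a,7,8,8a-hexahydronaphthalen-1(2H)-ylidene]-2-methylpropane-2-sulfinamide
Conditions: 15 (1.5 equiv), Ti(OEt)4 (3 equiv), THF, 50 °C
Reagents that add atoms: (R)-2-methylpropane-2-sulfinamide (compound 15), CC(C)(C)[S@](N)=O
Why: Ti(OEt)4-mediated condensation of a ketone with tert-butanesulfinamide should give the N-sulfinyl ketimine with sulfur anti to the branched α-carbon C-8a; no stereocentre is formed and the moderate temperature is chosen to spare the α-stereocentre.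

Step 10
Reactants: 16 (R)-N-[(1E,4R,4aR,8aS)-4-[(2R,5S)-5-chloro-2,6,6-trimethyloxan-2-yl]-6-methyl-3,4,4a,7,8,8a-hexahydronaphthalen-1(2H)-ylidene]-2-methylpropane-2-sulfinamide
Product: 17 (R)-N-[(1R,4R,4aR,8aS)-4-[(2R,5S)-5-chloro-2,6,6-trimethyloxan-2-yl]-1,6-dimethyl-1,2,3,4,4a,7,8,8a-octahydronaphthalen-1-yl]-2-methylpropane-2-sulfinamide
Conditions: AlMe3 (1.2 equiv), toluene, −78 °C; then MeLi (2.5 equiv), −78 °C
Reagents that add atoms: methyllithium, [Li]C
Why: AlMe3-promoted 1,2-addition of MeLi to an N-tert-butanesulfinyl ketimine: methyl should enter on the convex face of the cis-decalin, anti to the axial C-8 methylene beside the imine carbon, and the (R)-sulfinyl group directs to the same face through the chelated chair transition state, giving the equatorial C–N bond of (1R).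

Step 11
Reactants: 17 (R)-N-[(1R,4R,4aR,8aS)-4-[(2R,5S)-5-chloro-2,6,6-trimethyloxan-2-yl]-1,6-dimethyl-1,2,3,4,4a,7,8,8a-octahydronaphthalen-1-yl]-2-methylpropane-2-sulfinamide
Product: 19 N-[(1R,4R,4aR,8aS)-4-[(2R,5S)-5-chloro-2,6,6-trimethyloxan-2-yl]-1,6-dimethyl-1,2,3,4,4a,7,8,8a-octahydronaphthalen-1-yl]formamide, via amine hydrochloride 18 (not isolated)
Conditions: HCl (4 M in 1,4-dioxane, 2 equiv), MeOH, 0 °C → rt; concentrate; then Et3N, HCO2CH2CF3, THF, 60 °C
Reagents that add atoms: 2,2,2-trifluoroethyl formate, O=COCC(F)(F)F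
Why: Acidolysis of the N–S bond frees the hindered tertiary-alkyl amine as its salt, which the activated formate ester should N-formylate after neutralisation; no stereocentre is touched and the chloro-oxane and ring alkene tolerate brief exposure to HCl.

Compound list
1 | nerol, (2Z)-3,7-dimethylocta-2,6-dien-1-ol | CC(C)=CCC/C(C)=C\CO | starting material
2 | [(2S,3R)-3-methyl-3-(4-methylpent-3-en-1-yl)oxiran-2-yl]methanol | OC[C@@H]1O[C@]1(C)CCC=C(C)C | intermediate
3 | [2-(1,3-dioxolan-2-yl)ethyl]magnesium bromide | Br[Mg]CCC1OCCO1 | starting material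
4 | (2R,3R)-2-[2-(1,3-dioxolan-2-yl)ethyl]-3,7-dimethyloct-6-ene-1,3-diol | OC[C@H]([C@@](O)(C)CCC=C(C)C)CCC1OCCO1 | intermediate
5 | 1-(triphenyl-λ5-phosphanylidene)propan-2-one | CC(=O)C=P(c1ccccc1)(c1ccccc1)c1ccccc1 | starting material
6 | (2S,3R)-2-[2-(1,3-dioxolan-2-yl)ethyl]-3-hydroxy-3,7-dimethyloct-6-enal | O=C[C@H]([C@@](O)(C)CCC=C(C)C)CCC1OCCO1 | intermediate
7 | (3E,5R,6R)-5-[2-(1,3-dioxolan-2-yl)ethyl]-6-hydroxy-6,10-dimethylundeca-3,9-dien-2-one | CC(=O)/C=C/[C@H]([C@@](O)(C)CCC=C(C)C)CCC1OCCO1 | intermediate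
8 | (3E,5R,6R)-5-[2-(1,3-dioxolan-2-yl)ethyl]-2,6,10-trimethylundeca-1,3,9-trien-6-ol | C=C(C)/C=C/[C@H]([C@@](O)(C)CCC=C(C)C)CCC1OCCO1 | intermediate
9 | (4R,5R)-5-hydroxy-5,9-dimethyl-4-[(1E)-3-methylbuta-1,3-dien-1-yl]dec-8-enal (in equilibrium with its lactol) | C=C(C)/C=C/[C@H]([C@@](O)(C)CCC=C(C)C)CCC=O | intermediate
10 | vinylmagnesium bromide | C=C[Mg]Br | starting material
11 | (6R,7R)-7,11-dimethyl-6-[(1E)-3-methylbuta-1,3-dien-1-yl]dodeca-1,10-diene-3,7-diol (both C-3 epimers) | C=C(C)/C=C/[C@H]([C@@](O)(C)CCC=C(C)C)CCC(O)C=C | intermediate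
12 | (6R,7R)-7-hydroxy-7,11-dimethyl-6-[(1E)-3-methylbuta-1,3-dien-1-yl]dodeca-1,10-dien-3-one | C=C(C)/C=C/[C@H]([C@@](O)(C)CCC=C(C)C)CCC(=O)C=C | intermediate
13 | (4R,4aS,8aS)-4-[(2R)-2-hydroxy-6-methylhept-5-en-2-yl]-6-methyl-3,4,4a,7,8,8a-hexahydronaphthalen-1(2H)-one | CC1=C[C@H]2[C@H]([C@@](O)(C)CCC=C(C)C)CCC(=O)[C@H]2CC1 | intermediate
14 | (4R,4aS,8aS)-4-[(2R,5S)-5-chloro-2,6,6-trimethyloxan-2-yl]-6-methyl-3,4,4a,7,8,8a-hexahydronaphthalen-1(2H)-one | CC1=C[C@H]2[C@H]([C@@]3(C)CC[C@H](Cl)C(C)(C)O3)CCC(=O)[C@H]2CC1 | intermediate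
15 | (R)-2-methylpropane-2-sulfinamide | CC(C)(C)[S@](N)=O | starting material
16 | (R)-N-[(1E,4R,4aR,8aS)-4-[(2R,5S)-5-chloro-2,6,6-trimethyloxan-2-yl]-6-methyl-3,4,4a,7,8,8a-hexahydronaphthalen-1(2H)-ylidene]-2-methylpropane-2-sulfinamide | CC1=C[C@H]2[C@H]([C@@]3(C)CC[C@H](Cl)C(C)(C)O3)CC/C(=N\[S@](=O)C(C)(C)C)[C@H]2CC1 | intermediate
17 | (R)-N-[(1R,4R,4aR,8aS)-4-[(2R,5S)-5-chloro-2,6,6-trimethyloxan-2-yl]-1,6-dimethyl-1,2,3,4,4a,7,8,8a-octahydronaphthalen-1-yl]-2-methylpropane-2-sulfinamide | CC1=C[C@H]2[C@H]([C@@]3(C)CC[C@H](Cl)C(C)(C)O3)CC[C@@](C)(N[S@](=O)C(C)(C)C)[C@H]2CC1 | intermediate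
18 | (1R,4R,4aR,8aS)-4-[(2R,5S)-5-chloro-2,6,6-trimethyloxan-2-yl]-1,6-dimethyl-1,2,3,4,4a,7,8,8a-octahydronaphthalen-1-aminium chloride | CC1=C[C@H]2[C@H]([C@@]3(C)CC[C@H](Cl)C(C)(C)O3)CC[C@@](C)([NH3+])[C@H]2CC1.[Cl-] | intermediate
19 | N-[(1R,4R,4aR,8aS)-4-[(2R,5S)-5-chloro-2,6,6-trimethyloxan-2-yl]-1,6-dimethyl-1,2,3,4,4a,7,8,8a-octahydronaphthalen-1-yl]formamide | CC1=C[C@H]2[C@H]([C@@]3(C)CC[C@H](Cl)C(C)(C)O3)CC[C@@](C)(NC=O)[C@H]2CC1 | target

Total step count: 11. Longest linear sequence: 11 steps (from nerol 1).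

Steps most likely to fail

Step 8 (key step). Chlorenium transfer may also go to the ring alkene, closure may take the 5-exo course to the oxolane, or the two faces of the side-chain alkene may be poorly differentiated. The fallback runs from 13 to 14 and forms the C–O and C–Cl bonds separately. Epoxidation of the exposed side-chain alkene with the D-fructose-derived Shi ketone and KHSO5 (K2CO3 buffer, MeCN/CH2(OMe)2/H2O, 0 °C) should give, under reagent control, the epoxy alcohol (4R,4aS,8aS)-4-{(2R)-4-[(2R)-3,3-dimethyloxiran-2-yl]-2-hydroxybutan-2-yl}-6-methyl-3,4,4a,7,8,8a-hexahydronaphthalen-1(2H)-one F1. Camphorsulfonic acid (CH2Cl2, −20 °C) should then open the epoxide at its tertiary carbon in the 6-endo sense to the axial alcohol (4R,4aS,8aS)-4-[(2R,5R)-5-hydroxy-2,6,6-trimethyloxan-2-yl]-6-methyl-3,4,4a,7,8,8a-hexahydronaphthalen-1(2H)-one F2, to be separated from any oxolane isomer; the oxane is still the last ring closed. ClCH2SO2Cl and pyridine convert the alcohol into its chloromethanesulfonate, the C5 chloromethanesulfonate ester of F2 F3, and LiCl in DMF (60 °C) should displace this leaving group with inversion to give 14.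

Step 2. The magnesium alkoxide may undergo epoxide migration followed by attack at C-1, or the SN2 attack at the hindered C-2 may be too slow. The fallback runs from 2 to 4 and uses a carboxyl-activated epoxide. Oxidation of 2 with TEMPO/PhI(OAc)2 in MeCN/H2O should give (2R,3R)-3-methyl-3-(4-methylpent-3-en-1-yl)oxirane-2-carboxylic acid F4. The cuprate made from 3 (4 equiv) and CuI (2 equiv) in THF at −20 °C is expected to open this glycidic acid at the α-carbon with inversion, giving (2S,3R)-2-[2-(1,3-dioxolan-2-yl)ethyl]-3-hydroxy-3,7-dimethyloct-6-enoic acid F5. Reduction with LiAlH4 (THF, 0 °C → rt) returns diol 4.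

Step 9. The Lewis-acidic condensation at 50 °C may epimerise the α-stereocentre C-8a through the enamine tautomer (cis to trans ring fusion), or the hindered ketone may condense incompletely. The fallback runs from 14 to 18 and builds the C=N bond under buffered conditions. NH2OH·HCl and NaOAc (MeOH, rt) should give the oxime of 14 F6. Ph2PCl and Et3N (CH2Cl2, −40 °C → rt) rearrange it to the N-(diphenylphosphinoyl) ketimine of 14 F7. MeMgBr with CeCl3 (THF, −78 °C) should add from the same convex face to give N-[(1R,4R,4aR,8aS)-4-[(2R,5S)-5-chloro-2,6,6-trimethyloxan-2-yl]-1,6-dimethyl-1,2,3,4,4a,7,8,8a-octahydronaphthalen-1-yl]-P,P-diphenylphosphinic amide F8. HCl in MeOH cleaves the P–N bond to amine hydrochloride 18, which is formylated as in step 11.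

Further compounds
F1 | step 8 | (4R,4aS,8aS)-4-{(2R)-4-[(2R)-3,3-dimethyloxiran-2-yl]-2-hydroxybutan-2-yl}-6-methyl-3,4,4a,7,8,8a-hexahydronaphthalen-1(2H)-one | CC1=C[C@H]2[C@H]([C@@](O)(C)CC[C@H]3OC3(C)C)CCC(=O)[C@H]2CC1
F2 | step 8 | (4R,4aS,8aS)-4-[(2R,5R)-5-hydroxy-2,6,6-trimethyloxan-2-yl]-6-methyl-3,4,4a,7,8,8a-hexahydronaphthalen-1(2H)-one | CC1=C[C@H]2[C@H]([C@@]3(C)CC[C@@H](O)C(C)(C)O3)CCC(=O)[C@H]2CC1
F3 | step 8 | C5 chloromethanesulfonate ester of F2 | CC1=C[C@H]2[C@H]([C@@]3(C)CC[C@@H](OS(=O)(=O)CCl)C(C)(C)O3)CCC(=O)[C@H]2CC1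
F4 | step 2 | (2R,3R)-3-methyl-3-(4-methylpent-3-en-1-yl)oxirane-2-carboxylic acid | OC(=O)[C@@H]1O[C@]1(C)CCC=C(C)C
F5 | step 2 | (2S,3R)-2-[2-(1,3-dioxolan-2-yl)ethyl]-3-hydroxy-3,7-dimethyloct-6-enoic acid | OC(=O)[C@H]([C@@](O)(C)CCC=C(C)C)CCC1OCCO1
F6 | step 9 | oxime of 14 | CC1=C[C@H]2[C@H]([C@@]3(C)CC[C@H](Cl)C(C)(C)O3)CCC(=NO)[C@H]2CC1
F7 | step 9 | N-(diphenylphosphinoyl) ketimine of 14 | CC1=C[C@H]2[C@H]([C@@]3(C)CC[C@H](Cl)C(C)(C)O3)CCC(=NP(=O)(c3ccccc3)c3ccccc3)[C@H]2CC1
F8 | step 9 | N-[(1R,4R,4aR,8aS)-4-[(2R,5S)-5-chloro-2,6,6-trimethyloxan-2-yl]-1,6-dimethyl-1,2,3,4,4a,7,8,8a-octahydronaphthalen-1-yl]-P,P-diphenylphosphinic amide | CC1=C[C@H]2[C@H]([C@@]3(C)CC[C@H](Cl)C(C)(C)O3)CC[C@@](C)(NP(=O)(c3ccccc3)c3ccccc3)[C@H]2CC1
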